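## Plan

1. Retrosynthesis: (i) the three Si–O bonds (final desilylation); (ii) the C2–aryl bond of the oxolane, giving an arylzinc that carries one complete side chain and a 2-benzenesulfonyloxolane that carries the other; (iii) both aryl–O–C8 ether bonds, back to one (S)-lactate-derived α-tosyloxy ketone; (iv) the lactone precursor of the sulfone at C3–CH3 (enolate methylation) and C4–C5 (crotylation of an aryl aldehyde).
2. Enabling feature: C2 of the oxolane is bonded to the ring oxygen O1, so a leaving group at C2 ionises to the O1=C2 oxocarbenium ion of a five-membered ring. The trans C3/C4 methyl groups fix its envelope (C4 as flap), so an aryl nucleophile enters cis to the C3 methyl and trans to the C5 aryl.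
3. Forward order: tosylate 5 (3 steps); aryl bromide 12 from 5-bromosalicylaldehyde (etherification, Dakin oxidation, silylation, reduction, silylation); lactone 21 from silylated vanillin (crotylboration, hydroboration, oxidative lactonisation, methylation), then side chain, lactol and sulfone 27; union of 12 and 27; desilylation. The oxolane ring arises as the lactone in step 11 and is not opened again.
4. Stereochemistry: C8 and C8' from (S)-lactate by SN2 inversion; C7 and C7' by Felkin–Anh reduction; C5 and C4 by Brown (Z)-crotylboration; C3 by enolate methylation anti to the C4 methyl; C2 in the key step by inside attack on the oxocarbenium ion.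

Key step: step 19

Remark: aldehyde 13 and the THF solution of Grignard reagent 3 are taken as purchasable. Oxolane atoms are numbered O1, C2 (carrying the hydroxylated aryl ring), C3, C4, C5; the side chains are numbered C7 (carbinol) and C8 (aryloxy carbon).

## Route

**Part I – side-chain electrophile**

Step 1
Reactants: 1 ethyl (S)-lactate
Product: 2 (S)-2-hydroxy-N-methoxy-N-methylpropanamide
Conditions: MeNH(OMe)·HCl, i-PrMgCl, THF, −20 → 0 °C
Reagents that add atoms: N,O-dimethylhydroxylamine hydrochloride, CNOC.Cl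
Why: Direct Weinreb amidation of the ester by the chloromagnesium amide, in which the α-hydroxyl is held as its magnesium alkoxide so that the (S) centre should not enolise.

Step 2
Reactants: 2 (S)-2-hydroxy-N-methoxy-N-methylpropanamide; 3 3,4-dimethoxyphenylmagnesium bromide
Product: 4 (S)-1-(3,4-dimethoxyphenyl)-2-hydroxypropan-1-one
Conditions: 3 (2.5 equiv), THF, 0 °C → rt; aq. NH4Cl
Reagents that add atoms: none
Why: Weinreb ketone synthesis, in which the first equivalent deprotonates the hydroxyl and the second adds once to give a stable magnesium chelate that collapses to the ketone only on quench, so over-addition and loss of configuration are not expected.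

Step 3
Reactants: 4 (S)-1-(3,4-dimethoxyphenyl)-2-hydroxypropan-1-one
Product: 5 (S)-1-(3,4-dimethoxyphenyl)-1-oxopropan-2-yl 4-methylbenzenesulfonate
Conditions: Ts2O, pyridine, DMAP (cat.), CH2Cl2, 0 °C
Reagents that add atoms: p-toluenesulfonic anhydride, Cc1ccc(cc1)S(=O)(=O)OS(=O)(=O)c1ccc(C)cc1
Why: O-sulfonylation of the α-ketol with the anhydride (no chloride present that could displace the activated tosylate), with retention because the C–O bond is not broken.

**Part II – aryl bromide (precursor of the arylzinc)**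

Step 4
Reactants: 6 5-bromo-2-hydroxybenzaldehyde; 5 (S)-1-(3,4-dimethoxyphenyl)-1-oxopropan-2-yl 4-methylbenzenesulfonate
Product: 7 5-bromo-2-{[(2R)-1-(3,4-dimethoxyphenyl)-1-oxopropan-2-yl]oxy}benzaldehyde
Conditions: BEMP (1.0 equiv), MeCN, 0 °C → rt
Reagents that add atoms: none
Why: Williamson-type SN2 displacement of the carbonyl-activated secondary tosylate by the phenoxide formed with one equivalent of phosphazene base, which should invert (S) to (R) at the future C8 and leave no excess base to enolise the ketone or start an aldol onto the ortho aldehyde.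

Step 5
Reactants: 7 5-bromo-2-{[(2R)-1-(3,4-dimethoxyphenyl)-1-oxopropan-2-yl]oxy}benzaldehyde
Product: 9 (2R)-2-(4-bromo-2-hydroxyphenoxy)-1-(3,4-dimethoxyphenyl)propan-1-one, via aryl formate 8 (not isolated)
Conditions: mCPBA, CH2Cl2, 0 °C → rt; NaHCO3/Na2S2O3 wash; then Et3N (cat.), MeOH, 0 °C
Reagents that add atoms: mCPBA, OOC(=O)c1cccc(Cl)c1
Why: Dakin-type Baeyer–Villiger oxidation in which the ortho-alkoxy aryl group migrates in the Criegee adduct of the aldehyde (much faster than the aryl ketone reacts) to give the formate, which is methanolysed to the phenol without touching C8.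

Step 6
Reactants: 9 (2R)-2-(4-bromo-2-hydroxyphenoxy)-1-(3,4-dimethoxyphenyl)propan-1-one
Product: 10 (2R)-2-[4-bromo-2-(tert-butyldimethylsilyloxy)phenoxy]-1-(3,4-dimethoxyphenyl)propan-1-one
Conditions: TBSCl, imidazole, DMF, 0 °C → rt
Reagents that add atoms: tert-butyldimethylsilyl chloride, CC(C)(C)[Si](C)(C)Cl
Why: Imidazole-promoted silylation of the phenol, which also draws any cyclic hemiketal tautomer of 9 back to the open ketone and masks the acidic OH for the later organolithium step.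

Step 7
Reactants: 10 (2R)-2-[4-bromo-2-(tert-butyldimethylsilyloxy)phenoxy]-1-(3,4-dimethoxyphenyl)propan-1-one
Product: 11 (1R,2R)-2-[4-bromo-2-(tert-butyldimethylsilyloxy)phenoxy]-1-(3,4-dimethoxyphenyl)propan-1-ol
Conditions: polymer-supported borohydride (Amberlite IRA-400, BH4 form), MeOH, 0 °C
Reagents that add atoms: none
Why: Felkin–Anh (polar, non-chelating) hydride reduction: with an ammonium counter-ion no chelate forms, the C8–OAr bond lies anti to the incoming hydride, and attack past H rather than CH3 should set (1R), giving the threo (1R,2R) pair.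

Step 8
Reactants: 11 (1R,2R)-2-[4-bromo-2-(tert-butyldimethylsilyloxy)phenoxy]-1-(3,4-dimethoxyphenyl)propan-1-ol
Product: 12 (1R,2R)-2-[4-bromo-2-(tert-butyldimethylsilyloxy)phenoxy]-1-(tert-butyldimethylsilyloxy)-1-(3,4-dimethoxyphenyl)propane
Conditions: TBSOTf, 2,6-lutidine, CH2Cl2, −78 → 0 °C
Reagents that add atoms: tert-butyldimethylsilyl triflate, CC(C)(C)[Si](C)(C)OS(=O)(=O)C(F)(F)F
Why: Silyl triflate/lutidine silylation of the hindered secondary benzylic alcohol, which leaves both stereocentres untouched and removes the last acidic proton.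

**Part III – 2-sulfonyloxolane**

Step 9
Reactants: 13 4-(tert-butyldimethylsilyloxy)-3-methoxybenzaldehyde
Product: 15 (1S,2R)-1-[4-(tert-butyldimethylsilyloxy)-3-methoxyphenyl]-2-methylbut-3-en-1-ol, via diisopinocampheylborinate 14 (not isolated)
Conditions: cis-2-butene, n-BuLi, KOt-Bu, THF, −78 → −45 °C; (−)-Ipc2BOMe, −78 °C; BF3·OEt2; 13, −78 °C; then ethanolamine, rt
Reagents that add atoms: (Z)-crotyldiisopinocampheylborane (from (+)-α-pinene-derived (−)-Ipc2BOMe and cis-2-butene), C/C=C\CB([C@@H]1C[C@@H]2C[C@H]([C@H]1C)C2(C)C)[C@@H]1C[C@@H]2C[C@H]([C@H]1C)C2(C)C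
Why: Brown asymmetric crotylboration through a closed chair transition state, in which the Z geometry gives the syn relationship and the Ipc groups derived from (+)-α-pinene direct the crotyl group to the aldehyde face that should give (1S,2R), the future C5 and C4.

Step 10
Reactants: 15 (1S,2R)-1-[4-(tert-butyldimethylsilyloxy)-3-methoxyphenyl]-2-methylbut-3-en-1-ol
Product: 17 (1S,2R)-1-[4-(tert-butyldimethylsilyloxy)-3-methoxyphenyl]-2-methylbutane-1,4-diol, via B-alkyl-9-BBN adduct 16 (not isolated)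
Conditions: 9-BBN (2.5 equiv), THF, 0 °C → rt; then 30% H2O2, aq. NaOAc, 0 °C → rt
Reagents that add atoms: hydrogen peroxide, OO
Why: Anti-Markovnikov hydroboration of the terminal alkene with a bulky borane followed by buffered oxidation (mild enough for the aryl silyl ether), with no stereocentre formed or disturbed.

Step 11
Reactants: 17 (1S,2R)-1-[4-(tert-butyldimethylsilyloxy)-3-methoxyphenyl]-2-methylbutane-1,4-diol
Product: 19 (4R,5S)-5-[4-(tert-butyldimethylsilyloxy)-3-methoxyphenyl]-4-methyloxolan-2-one, via lactol 18 (not isolated)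
Conditions: TEMPO (cat.), PhI(OAc)2, CH2Cl2, rt
Reagents that add atoms: none
Why: TEMPO/PhI(OAc)2 oxidative lactonisation, in which the oxoammonium salt oxidises the primary alcohol selectively, the aldehyde closes onto the benzylic hydroxyl (5-exo-trig) and the lactol is oxidised on to the γ-lactone.

Step 12
Reactants: 19 (4R,5S)-5-[4-(tert-butyldimethylsilyloxy)-3-methoxyphenyl]-4-methyloxolan-2-one
Product: 21 (3R,4R,5S)-5-[4-(tert-butyldimethylsilyloxy)-3-methoxyphenyl]-3,4-dimethyloxolan-2-one, via lithium enolate 20 (not isolated)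
Conditions: LDA, THF, −78 °C; MeI, −78 → −40 °C
Reagents that add atoms: iodomethane, CI
Why: Alkylation of the lactone enolate, in which iodomethane should approach anti to the adjacent C4 methyl (which shares a face with the C5 aryl), giving the 3,4-trans (3R) isomer that is also the more stable epimer.

Step 13
Reactants: 21 (3R,4R,5S)-5-[4-(tert-butyldimethylsilyloxy)-3-methoxyphenyl]-3,4-dimethyloxolan-2-one
Product: 22 (3R,4R,5S)-5-(4-hydroxy-3-methoxyphenyl)-3,4-dimethyloxolan-2-one
Conditions: TBAF, AcOH, THF, 0 °C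
Reagents that add atoms: none
Why: Fluoride cleavage of the aryl silyl ether, buffered with acetic acid so that the lactone and its α-centre are not attacked.

Step 14
Reactants: 22 (3R,4R,5S)-5-(4-hydroxy-3-methoxyphenyl)-3,4-dimethyloxolan-2-one; 5 (S)-1-(3,4-dimethoxyphenyl)-1-oxopropan-2-yl 4-methylbenzenesulfonate
Product: 23 (3R,4R,5S)-5-(4-{[(2R)-1-(3,4-dimethoxyphenyl)-1-oxopropan-2-yl]oxy}-3-methoxyphenyl)-3,4-dimethyloxolan-2-one
Conditions: BEMP (1.0 equiv), MeCN, rt
Reagents that add atoms: none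
Why: The same SN2 etherification as in step 4, with inversion to (R) at C8' and with the phenoxide too weak a base to enolise the lactone or the product ketone.

Step 15
Reactants: 23 (3R,4R,5S)-5-(4-{[(2R)-1-(3,4-dimethoxyphenyl)-1-oxopropan-2-yl]oxy}-3-methoxyphenyl)-3,4-dimethyloxolan-2-one
Product: 24 (3R,4R,5S)-5-(4-{[(1R,2R)-1-(3,4-dimethoxyphenyl)-1-hydroxypropan-2-yl]oxy}-3-methoxyphenyl)-3,4-dimethyloxolan-2-one
Conditions: polymer-supported borohydride (Amberlite IRA-400, BH4 form), MeOH/THF, 0 °C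
Reagents that add atoms: none
Why: Felkin–Anh reduction as in step 7, which should set (1R) at C7' and give the threo pair, while the γ-lactone is not reduced by borohydride at 0 °C.

Step 16
Reactants: 24 (3R,4R,5S)-5-(4-{[(1R,2R)-1-(3,4-dimethoxyphenyl)-1-hydroxypropan-2-yl]oxy}-3-methoxyphenyl)-3,4-dimethyloxolan-2-one
Product: 25 (3R,4R,5S)-5-(4-{[(1R,2R)-1-(tert-butyldimethylsilyloxy)-1-(3,4-dimethoxyphenyl)propan-2-yl]oxy}-3-methoxyphenyl)-3,4-dimethyloxolan-2-one
Conditions: TBSOTf, 2,6-lutidine, CH2Cl2, −78 → 0 °C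
Reagents that add atoms: tert-butyldimethylsilyl triflate, CC(C)(C)[Si](C)(C)OS(=O)(=O)C(F)(F)F
Why: Silylation of the secondary benzylic alcohol with the triflate and a hindered base that is too weak to enolise the lactone.

Step 17
Reactants: 25 (3R,4R,5S)-5-(4-{[(1R,2R)-1-(tert-butyldimethylsilyloxy)-1-(3,4-dimethoxyphenyl)propan-2-yl]oxy}-3-methoxyphenyl)-3,4-dimethyloxolan-2-one
Product: 26 (3R,4R,5S)-5-(4-{[(1R,2R)-1-(tert-butyldimethylsilyloxy)-1-(3,4-dimethoxyphenyl)propan-2-yl]oxy}-3-methoxyphenyl)-3,4-dimethyloxolan-2-ol (anomer mixture)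
Conditions: DIBAL-H (1.1 equiv), CH2Cl2, −78 °C; Rochelle salt
Reagents that add atoms: none
Why: Partial reduction of the lactone to the lactol, since the aluminium hemiacetal formed at −78 °C is stable until work-up.

Step 18
Reactants: 26 (3R,4R,5S)-5-(4-{[(1R,2R)-1-(tert-butyldimethylsilyloxy)-1-(3,4-dimethoxyphenyl)propan-2-yl]oxy}-3-methoxyphenyl)-3,4-dimethyloxolan-2-ol
Product: 27 (3R,4R,5S)-2-(benzenesulfonyl)-5-(4-{[(1R,2R)-1-(tert-butyldimethylsilyloxy)-1-(3,4-dimethoxyphenyl)propan-2-yl]oxy}-3-methoxyphenyl)-3,4-dimethyloxolane (anomer mixture)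
Conditions: PhSO2H, CaCl2, CH2Cl2, rt
Reagents that add atoms: benzenesulfinic acid, O=S(O)c1ccccc1
Why: Ley-type anomeric sulfone formation, an acid-promoted exchange of the lactol hydroxyl for sulfinate (S-attack) through the oxocarbenium ion with CaCl2 taking up the water; the anomer ratio is of no consequence.

**Part IV – union and release**

Step 19
Reactants: 12 (1R,2R)-2-[4-bromo-2-(tert-butyldimethylsilyloxy)phenoxy]-1-(tert-butyldimethylsilyloxy)-1-(3,4-dimethoxyphenyl)propane; 27 (3R,4R,5S)-2-(benzenesulfonyl)-5-(4-{[(1R,2R)-1-(tert-butyldimethylsilyloxy)-1-(3,4-dimethoxyphenyl)propan-2-yl]oxy}-3-methoxyphenyl)-3,4-dimethyloxolane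
Product: 30 (2S,3R,4R,5S)-2-{3-(tert-butyldimethylsilyloxy)-4-[(1R,2R)-1-(tert-butyldimethylsilyloxy)-1-(3,4-dimethoxyphenyl)propan-2-yloxy]phenyl}-5-{4-[(1R,2R)-1-(tert-butyldimethylsilyloxy)-1-(3,4-dimethoxyphenyl)propan-2-yloxy]-3-methoxyphenyl}-3,4-dimethyloxolane, via aryllithium 28 (not isolated), via arylzinc bromide 29 (not isolated)
Conditions: 12 (1.5 equiv), n-BuLi, THF, −78 °C; ZnBr2 (1.5 equiv), −78 °C → rt; then 27, THF, rt
Reagents that add atoms: none
Why: ZnBr2 ionises either anomer of sulfone 27 to the same O1=C2 oxocarbenium ion (so the anomer mixture converges), and arylzinc 29 transfers its aryl group to C2 in an SN1-type substitution; the closest known reaction type is the coupling of organozinc reagents with 2-benzenesulfonyl cyclic ethers, which has been used with simple arylzincs on 5-aryl-3,4-dimethyl-2-sulfonyloxolanes. No ring is closed, because the oxolane is already in place and only its exocyclic C2–aryl bond is made. The new stereocentre C2 is controlled by the ring: in the favoured envelope C4 is the flap, the trans C3 and C4 methyl groups are pseudoequatorial and the C5 aryl is pseudoaxial, and attack on the inside face of this envelope (staggered with respect to C3) should place the incoming aryl cis to the C3 methyl and trans to the C5 aryl, i.e. (2S). The step needs facial selectivity at C2 and ionisation of the anomeric C–S bond only; the first is secured by the trans-dimethyl pattern that fixes the envelope, the second by the mild Lewis acid, which should leave the benzylic silyl ethers and the C5–O bond alone. The arylzinc bromide does not attack silyl ethers, so the complete protected side chains with C7, C8, C7' and C8' arrive intact.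

Step 20
Reactants: 30 (2S,3R,4R,5S)-2-{3-(tert-butyldimethylsilyloxy)-4-[(1R,2R)-1-(tert-butyldimethylsilyloxy)-1-(3,4-dimethoxyphenyl)propan-2-yloxy]phenyl}-5-{4-[(1R,2R)-1-(tert-butyldimethylsilyloxy)-1-(3,4-dimethoxyphenyl)propan-2-yloxy]-3-methoxyphenyl}-3,4-dimethyloxolane
Product: 31 manassantin B1
Conditions: TBAF (4 equiv), THF, 0 °C → rt
Reagents that add atoms: none
Why: Global fluoride desilylation, in which Si–F bond formation cleaves the aryl and the two secondary silyl ethers under conditions that touch neither the benzylic ethers nor any stereocentre.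

## Compound list

1 | ethyl (S)-lactate | C[C@H](O)C(=O)OCC | starting material
2 | (S)-2-hydroxy-N-methoxy-N-methylpropanamide | C[C@H](O)C(=O)N(C)OC | intermediate
3 | 3,4-dimethoxyphenylmagnesium bromide | COc1ccc([Mg]Br)cc1OC | starting material
4 | (S)-1-(3,4-dimethoxyphenyl)-2-hydroxypropan-1-one | C[C@H](O)C(=O)c1ccc(OC)c(OC)c1 | intermediate
5 | (S)-1-(3,4-dimethoxyphenyl)-1-oxopropan-2-yl 4-methylbenzenesulfonate | C[C@H](OS(=O)(=O)c1ccc(C)cc1)C(=O)c1ccc(OC)c(OC)c1 | intermediate
6 | 5-bromo-2-hydroxybenzaldehyde | O=Cc1cc(Br)ccc1O | starting material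
7 | 5-bromo-2-{[(2R)-1-(3,4-dimethoxyphenyl)-1-oxopropan-2-yl]oxy}benzaldehyde | COc1ccc(C(=O)[C@@H](C)Oc2ccc(Br)cc2C=O)cc1OC | intermediate
8 | 5-bromo-2-{[(2R)-1-(3,4-dimethoxyphenyl)-1-oxopropan-2-yl]oxy}phenyl formate | COc1ccc(C(=O)[C@@H](C)Oc2ccc(Br)cc2OC=O)cc1OC | intermediate (not isolated)
9 | (2R)-2-(4-bromo-2-hydroxyphenoxy)-1-(3,4-dimethoxyphenyl)propan-1-one | COc1ccc(C(=O)[C@@H](C)Oc2ccc(Br)cc2O)cc1OC | intermediate
10 | (2R)-2-[4-bromo-2-(tert-butyldimethylsilyloxy)phenoxy]-1-(3,4-dimethoxyphenyl)propan-1-one | COc1ccc(C(=O)[C@@H](C)Oc2ccc(Br)cc2O[Si](C)(C)C(C)(C)C)cc1OC | intermediate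
11 | (1R,2R)-2-[4-bromo-2-(tert-butyldimethylsilyloxy)phenoxy]-1-(3,4-dimethoxyphenyl)propan-1-ol | COc1ccc([C@@H](O)[C@@H](C)Oc2ccc(Br)cc2O[Si](C)(C)C(C)(C)C)cc1OC | intermediate
12 | (1R,2R)-2-[4-bromo-2-(tert-butyldimethylsilyloxy)phenoxy]-1-(tert-butyldimethylsilyloxy)-1-(3,4-dimethoxyphenyl)propane | COc1ccc([C@@H](O[Si](C)(C)C(C)(C)C)[C@@H](C)Oc2ccc(Br)cc2O[Si](C)(C)C(C)(C)C)cc1OC | intermediate
13 | 4-(tert-butyldimethylsilyloxy)-3-methoxybenzaldehyde | COc1cc(C=O)ccc1O[Si](C)(C)C(C)(C)C | starting material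
14 | diisopinocampheylborinate of 15 | C=C[C@@H](C)[C@H](OB([C@@H]1C[C@@H]2C[C@H]([C@H]1C)C2(C)C)[C@@H]1C[C@@H]2C[C@H]([C@H]1C)C2(C)C)c1ccc(O[Si](C)(C)C(C)(C)C)c(OC)c1 | intermediate (not isolated)
15 | (1S,2R)-1-[4-(tert-butyldimethylsilyloxy)-3-methoxyphenyl]-2-methylbut-3-en-1-ol | C=C[C@@H](C)[C@H](O)c1ccc(O[Si](C)(C)C(C)(C)C)c(OC)c1 | intermediate
16 | B-[(3R,4S)-4-aryl-4-hydroxy-3-methylbutyl]-9-borabicyclo[3.3.1]nonane | C1CCC2CCCC1B2CC[C@@H](C)[C@H](O)c1ccc(O[Si](C)(C)C(C)(C)C)c(OC)c1 | intermediate (not isolated)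
17 | (1S,2R)-1-[4-(tert-butyldimethylsilyloxy)-3-methoxyphenyl]-2-methylbutane-1,4-diol | OCC[C@@H](C)[C@H](O)c1ccc(O[Si](C)(C)C(C)(C)C)c(OC)c1 | intermediate
18 | (4R,5S)-5-[4-(tert-butyldimethylsilyloxy)-3-methoxyphenyl]-4-methyloxolan-2-ol | OC1C[C@@H](C)[C@H](O1)c2ccc(O[Si](C)(C)C(C)(C)C)c(OC)c2 | intermediate (not isolated)
19 | (4R,5S)-5-[4-(tert-butyldimethylsilyloxy)-3-methoxyphenyl]-4-methyloxolan-2-one | O=C1C[C@@H](C)[C@H](O1)c2ccc(O[Si](C)(C)C(C)(C)C)c(OC)c2 | intermediate
20 | lithium enolate of 19 | [Li]OC1=C[C@@H](C)[C@H](O1)c2ccc(O[Si](C)(C)C(C)(C)C)c(OC)c2 | intermediate (not isolated)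
21 | (3R,4R,5S)-5-[4-(tert-butyldimethylsilyloxy)-3-methoxyphenyl]-3,4-dimethyloxolan-2-one | O=C1[C@H](C)[C@@H](C)[C@H](O1)c2ccc(O[Si](C)(C)C(C)(C)C)c(OC)c2 | intermediate
22 | (3R,4R,5S)-5-(4-hydroxy-3-methoxyphenyl)-3,4-dimethyloxolan-2-one | O=C1[C@H](C)[C@@H](C)[C@H](O1)c2ccc(O)c(OC)c2 | intermediate
23 | (3R,4R,5S)-5-(4-{[(2R)-1-(3,4-dimethoxyphenyl)-1-oxopropan-2-yl]oxy}-3-methoxyphenyl)-3,4-dimethyloxolan-2-one | O=C1[C@H](C)[C@@H](C)[C@H](O1)c2ccc(O[C@H](C)C(=O)c3ccc(OC)c(OC)c3)c(OC)c2 | intermediate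
24 | (3R,4R,5S)-5-(4-{[(1R,2R)-1-(3,4-dimethoxyphenyl)-1-hydroxypropan-2-yl]oxy}-3-methoxyphenyl)-3,4-dimethyloxolan-2-one | O=C1[C@H](C)[C@@H](C)[C@H](O1)c2ccc(O[C@H](C)[C@H](O)c3ccc(OC)c(OC)c3)c(OC)c2 | intermediate
25 | (3R,4R,5S)-5-(4-{[(1R,2R)-1-(tert-butyldimethylsilyloxy)-1-(3,4-dimethoxyphenyl)propan-2-yl]oxy}-3-methoxyphenyl)-3,4-dimethyloxolan-2-one | O=C1[C@H](C)[C@@H](C)[C@H](O1)c2ccc(O[C@H](C)[C@H](O[Si](C)(C)C(C)(C)C)c3ccc(OC)c(OC)c3)c(OC)c2 | intermediate
26 | (3R,4R,5S)-5-(4-{[(1R,2R)-1-(tert-butyldimethylsilyloxy)-1-(3,4-dimethoxyphenyl)propan-2-yl]oxy}-3-methoxyphenyl)-3,4-dimethyloxolan-2-ol (anomer mixture) | OC1[C@H](C)[C@@H](C)[C@H](O1)c2ccc(O[C@H](C)[C@H](O[Si](C)(C)C(C)(C)C)c3ccc(OC)c(OC)c3)c(OC)c2 | intermediate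
27 | (3R,4R,5S)-2-(benzenesulfonyl)-5-(4-{[(1R,2R)-1-(tert-butyldimethylsilyloxy)-1-(3,4-dimethoxyphenyl)propan-2-yl]oxy}-3-methoxyphenyl)-3,4-dimethyloxolane (anomer mixture) | O=S(=O)(c1ccccc1)C1[C@H](C)[C@@H](C)[C@H](O1)c2ccc(O[C@H](C)[C@H](O[Si](C)(C)C(C)(C)C)c3ccc(OC)c(OC)c3)c(OC)c2 | intermediate
28 | aryllithium from 12 (Li in place of Br) | COc1ccc([C@@H](O[Si](C)(C)C(C)(C)C)[C@@H](C)Oc2ccc([Li])cc2O[Si](C)(C)C(C)(C)C)cc1OC | intermediate (not isolated)
29 | arylzinc bromide from 12 (ZnBr in place of Br) | COc1ccc([C@@H](O[Si](C)(C)C(C)(C)C)[C@@H](C)Oc2ccc([Zn]Br)cc2O[Si](C)(C)C(C)(C)C)cc1OC | intermediate (not isolated)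
30 | tris-TBS ether of manassantin B1 (full name in step 19) | COc1ccc([C@@H](O[Si](C)(C)C(C)(C)C)[C@@H](C)Oc2ccc([C@H]3O[C@H](c4ccc(O[C@H](C)[C@H](O[Si](C)(C)C(C)(C)C)c5ccc(OC)c(OC)c5)c(OC)c4)[C@H](C)[C@H]3C)cc2O[Si](C)(C)C(C)(C)C)cc1OC | intermediate
31 | manassantin B1 | COc1ccc([C@@H](O)[C@@H](C)Oc2ccc([C@H]3O[C@H](c4ccc(O[C@H](C)[C@H](O)c5ccc(OC)c(OC)c5)c(OC)c4)[C@H](C)[C@H]3C)cc2O)cc1OC | target

## Count and risks

Total step count: 20. Longest linear sequence: 12 steps (13 → 31, steps 9–20).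

**Step 19 (key union).** What may go wrong: capture of the oxocarbenium ion by the bulky, fully elaborated arylzinc may be slow, so that elimination to the dihydrofuran or erosion of facial selectivity at C2 competes. Fallback (the side chain is built after the union): it sets out from sulfone 27. Commercial 2-(benzyloxy)-4-bromophenol (Oc1ccc(Br)cc1OCc1ccccc1) is silylated (TBSCl, imidazole) to [2-(benzyloxy)-4-bromophenoxy](tert-butyl)dimethylsilane F1. Its small arylzinc (n-BuLi, then ZnBr2) is coupled with 27 as in step 19, the closest literature case, to give the 2-[3-(benzyloxy)-4-(tert-butyldimethylsilyloxy)phenyl]oxolane F2. Selective methanolysis of the aryl silyl ether (K2CO3, MeOH) should give the phenol F3, which has no neighbouring silyl group that could migrate. Etherification with 5 (BEMP) gives the ketone F4, and the borohydride resin gives the threo alcohol F5. TBAF then gives O-benzyl manassantin B1 F6, and hydrogenolysis (H2, Pd/C, EtOAc) comes back to the route at 31.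

**Step 15 (and its twin, step 7).** What may go wrong: partial chelation or hydrogen-bond organisation of the α-aryloxy ketone may lower the Felkin preference, so that the erythro carbinol forms as well. Fallback (catalyst control in place of substrate control): asymmetric transfer hydrogenation with RuCl[(S,S)-TsDPEN](p-cymene) in HCO2H/Et3N delivers hydride in an outer-sphere step that cannot pass through a chelate, to the face that gives the (1R) carbinol. It sets out from 23 and comes back at 24, and likewise from 10 to 11; no new compound is made (F0).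

**Step 4 (and step 14).** What may go wrong: base-mediated enolisation of the tosylate or of the product may erode the configuration at C8, and the enolate may close onto the ortho aldehyde in an aldol reaction. Fallback (in situ activation of the alcohol under neutral conditions): Mitsunobu etherification of phenol 6 with hydroxy ketone 4 (PPh3, DIAD, THF, 0 °C) proceeds with inversion. It sets out from 4 and 6 and comes back at 7; no new compound is made (F0).

## Further compounds

F1 | step 19 | [2-(benzyloxy)-4-bromophenoxy](tert-butyl)dimethylsilane | CC(C)(C)[Si](C)(C)Oc1ccc(Br)cc1OCc1ccccc1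
F2 | step 19 | (2S,3R,4R,5S)-2-[3-(benzyloxy)-4-(tert-butyldimethylsilyloxy)phenyl]-5-(4-{[(1R,2R)-1-(tert-butyldimethylsilyloxy)-1-(3,4-dimethoxyphenyl)propan-2-yl]oxy}-3-methoxyphenyl)-3,4-dimethyloxolane | CC(C)(C)[Si](C)(C)Oc1ccc([C@H]2O[C@H](c3ccc(O[C@H](C)[C@H](O[Si](C)(C)C(C)(C)C)c4ccc(OC)c(OC)c4)c(OC)c3)[C@H](C)[C@H]2C)cc1OCc1ccccc1
F3 | step 19 | phenol from F2 (free OH para to the oxolane) | Oc1ccc([C@H]2O[C@H](c3ccc(O[C@H](C)[C@H](O[Si](C)(C)C(C)(C)C)c4ccc(OC)c(OC)c4)c(OC)c3)[C@H](C)[C@H]2C)cc1OCc1ccccc1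
F4 | step 19 | (2R)-aryloxy ketone from F3 and 5 | COc1ccc(C(=O)[C@@H](C)Oc2ccc([C@H]3O[C@H](c4ccc(O[C@H](C)[C@H](O[Si](C)(C)C(C)(C)C)c5ccc(OC)c(OC)c5)c(OC)c4)[C@H](C)[C@H]3C)cc2OCc2ccccc2)cc1OC
F5 | step 19 | (1R,2R) alcohol from F4 | COc1ccc([C@@H](O)[C@@H](C)Oc2ccc([C@H]3O[C@H](c4ccc(O[C@H](C)[C@H](O[Si](C)(C)C(C)(C)C)c5ccc(OC)c(OC)c5)c(OC)c4)[C@H](C)[C@H]3C)cc2OCc2ccccc2)cc1OC
F6 | step 19 | O-benzyl manassantin B1 | COc1ccc([C@@H](O)[C@@H](C)Oc2ccc([C@H]3O[C@H](c4ccc(O[C@H](C)[C@H](O)c5ccc(OC)c(OC)c5)c(OC)c4)[C@H](C)[C@H]3C)cc2OCc2ccccc2)cc1OC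
F0 | step 15 | none | none
F0 | step 4 | none | none
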